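All runs are calculated for an exercise.

| flask | substrate | enzyme | remark | time |
|---|---|---|---|---|
| amber | 25 mM | 5 µM | run made earlier |  |
| red | 12 mM | 5 µM | run made earlier |  |
| teal | 19 mM | 5 µM | run made earlier |  |
| delta | 25 mM (fed, over 4.00 min) | 5.0 µM | all but substrate at the start; substrate goes in evenly over 4.00 min, the run ends at 5.0 min | 5.0 min |
| eta | 25 mM | 5.0 µM | everything together in a closed stirred flask, run for 5.0 min | 5.0 min |
| alpha | 25 mM | 5.0 µM | one stirred flow tank at steady state, fed with the mixture as stated, mean residence time 5.0 min |  |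

| run | time / min | target / % | substrate / % |
|---|---|---|---|
| amber | 0.417 | 11.1 | 87.0 |
| amber | 0.833 | 20.5 | 74.3 |
| amber | 1.33 | 28.7 | 58.2 |
| amber | 1.50 | 31.5 | 53.9 |
| amber | 2.00 | 36.8 | 39.7 |
| amber | 2.50 | 39.7 | 28.2 |
| amber | 3.00 | 39.9 | 18.8 |
| red | 0.333 | 17.5 | 81.1 |
| red | 1.00 | 37.2 | 50.2 |
| red | 1.50 | 44.6 | 33.5 |
| red | 2.50 | 42.5 | 13.6 |
| red | 4.00 | 33.3 | 4.0 |
| red | 5.00 | 29.5 | 0.9 |
| red | 6.00 | 27.1 | 1.0 |
| teal | 0.333 | 12.1 | 86.8 |
| teal | 1.00 | 30.5 | 60.3 |
| teal | 1.50 | 37.8 | 43.6 |
| teal | 2.50 | 43.0 | 19.7 |
| teal | 4.00 | 35.6 | 5.2 |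
| teal | 5.00 | 30.7 | 1.8 |
| teal | 6.00 | 27.4 | 0.7 |

(scatter of a reading: 0.3 percentage points)

- the stated concentrations are those of everything mixed, before any reaction; amounts are the same in each set-up
- the feed brings no volume worth counting
- the earlier runs were made in a closed, stirred flask

* the set-up with the highest amount of target at the outlet or at the end, in percent of the substrate put in ("none" if the first two lie within 2 percentage points) (delta / eta / alpha / none)
* amount of target at the outlet or at the end, in percent of the substrate put in, delta
* amount of target at the outlet or at the end, in percent of the substrate put in, eta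
* amount of target at the outlet or at the end, in percent of the substrate put in, alpha

1. With the enzyme held at 5 µM, the amber substrate readings fell along a nearly straight line: between 0.417 min and 2.00 min their slope was 7.47 mM min⁻¹. I froze this reading as the ceiling rate.

2. The red tail was curved instead. Between 2.50 min and 4.00 min, c(substrate) gave a clearance constant, the pseudo-first-order constant at this enzyme level, of 0.816 min⁻¹.

3. The knee concentration, the c(substrate) at which the ceiling line and the first-order line meet, was 9.16 mM.

4. I drew eta on amber's charge. The straight line reached the knee at 2.12 min, and the exponential then gave, by my reckoning, 3.50% of the substrate at 5.0 min. The amber target readings stood at 39.7% at 2.50 min and 39.9% at 3.00 min, both later than that knee time.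

5. In delta the feed of 6.25 mM min⁻¹ was lower than the ceiling. So I drew c(substrate) climbing towards 7.66 mM, a plateau below the knee, and I reckoned 13.0% of the substrate left at the end.

6. The forecast gave 38% for delta, 32% for eta and 32% for alpha, and chose delta. It expected delta to end “with about 15% substrate unreacted”, against my 13.0%.

    target ⇌ isomer of the product (K = 3.20, k = 0.612 min⁻¹)
    substrate + enzyme → target + enzyme, rate k2*[substrate]*[enzyme]/(1 + ([substrate]/Km2) + ([substrate]/Ksi2)^2) (0.0599 M, 19.3 mM, k = 1.88 × 10⁵ M⁻¹ min⁻¹)

7. The flask gave 37.6% in delta, 32.0% in eta and 31.4% in alpha, so delta stood highest. With the dose spread over a tenth of the run, delta gave 32.4%, level with eta. At the stated feed, delta's c(substrate) peaked at 7.94 mM, under the knee. For the alpha tank, the clearance constant with the residence time of 5.0 min gave 4.92 mM, and the tank held 4.90 mM, also below the knee.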